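**Assumption (one line):** from the SMILES the carbinol carbon C3 is read as R and the triaryl-type methine C7 as S (heptane locants, C1 = ArCH2), and the methoxymethyl (MOM) ethers of p-cresol, resorcinol and 4-bromophenol are taken as purchasable (each is otherwise one MOMCl step from the phenol).

## Retrosynthetic overview

1. Target ⇒ its penta-MOM ether; the aryl–C(=O) bond of the chalcone is cut to a ring A aryllithium (from the aryl bromide) and an (E)-cinnamoyl Weinreb amide (Heck product).
2. Key cut C6–C7: a diarylmethyl radical, made by C–H abstraction from ring A–CH2–aryl, is joined to an (E)-alkenyl bromide on a chiral nickel catalyst under photoredox conditions; this sets C7 (S) and carries the E alkene over.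
3. Alkenyl bromide ⇒ terminal alkyne (hydrozirconation/bromination) ⇒ (R)-epichlorohydrin + benzylic Grignard reagent + acetylide; C3 (R) comes from the chiral pool.
4. Diarylmethane ⇒ ortho-lithiated resorcinol bis-MOM ether + 4-(MOMO)benzyl bromide (from p-cresol MOM ether); the third ring A oxygen (the OMe) comes from Ir-catalysed C–H borylation/oxidation/methylation.
5. No ring is formed: the four benzene rings are bought and joined in the order ring A + benzyl unit, then the heptenyl chain with its aryl ring, then chalcone ring B.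

## Route

Step 1
Reactants: 1 1-(methoxymethoxy)-4-methylbenzene
Product: 2 1-(bromomethyl)-4-(methoxymethoxy)benzene
Conditions: NBS (1.05 equiv), AIBN (5 mol %), PhCF3, 85 °C
Reagents that add atoms: N-bromosuccinimide, O=C1CCC(=O)N1Br
Why: Wohl–Ziegler radical benzylic bromination; the non-polar medium and low Br2 concentration favour the benzylic chain over ring bromination, and the acetal survives the short acid-free run.

Step 2
Reactants: 3 1,3-bis(methoxymethoxy)benzene; 2 1-(bromomethyl)-4-(methoxymethoxy)benzene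
Product: 5 2-[4-(methoxymethoxy)benzyl]-1,3-bis(methoxymethoxy)benzene, via 2,6-bis(methoxymethoxy)phenyllithium 4 (not isolated)
Conditions: 3, n-BuLi (1.1 equiv), THF, 0 °C, 1 h; CuBr·SMe2 (10 mol %), then 2, −40 °C to rt; H2O
Reagents that add atoms: none
Why: Directed ortho-metalation occurs only at C2 between the two OMOM groups, and copper-catalysed SN2 benzylation of the aryllithium suppresses halogen–metal exchange.

Step 3
Reactants: 5 2-[4-(methoxymethoxy)benzyl]-1,3-bis(methoxymethoxy)benzene
Product: 8 5-methoxy-1,3-bis(methoxymethoxy)-2-[4-(methoxymethoxy)benzyl]benzene, via arylboronic pinacol ester 6 (not isolated), via phenol 7 (not isolated)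
Conditions: [Ir(OMe)(cod)]2 (1.5 mol %), dtbpy (3 mol %), B2pin2 (0.6 equiv), THF, 80 °C; then NaOH (aq), H2O2, 0 °C to rt; then Me2SO4, Bu4NBr (5 mol %), rt
Reagents that add atoms: hydrogen peroxide, OO; dimethyl sulfate, COS(=O)(=O)OC
Why: Sterically controlled iridium-catalysed C–H borylation takes the only ring C–H without an ortho neighbour (para to the benzyl group on ring A), and boronate oxidation followed by Williamson methylation of the phenoxide in the same basic pot installs the OMe without touching the MOM ethers.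

Step 4
Reactants: 2 1-(bromomethyl)-4-(methoxymethoxy)benzene; 9 (R)-2-(chloromethyl)oxirane
Product: 11 (R)-1-chloro-4-[4-(methoxymethoxy)phenyl]butan-2-ol, via 4-(methoxymethoxy)benzylmagnesium bromide 10 (not isolated)
Conditions: 2, Mg (3 equiv), Et2O, 0 °C, slow addition; then 9, CuBr·SMe2 (10 mol %), THF, −40 to −20 °C; H2O
Reagents that add atoms: none
Why: Copper-catalysed SN2 opening of the epoxide at its CH2 terminus by the benzylic Grignard reagent leaves the stereocentre untouched, so (R)-epichlorohydrin gives the (R)-chlorohydrin.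

Step 5
Reactants: 11 (R)-1-chloro-4-[4-(methoxymethoxy)phenyl]butan-2-ol; 12 lithium acetylide–ethylenediamine complex (LiC≡CH·H2NCH2CH2NH2)
Product: 14 (R)-1-[4-(methoxymethoxy)phenyl]hex-5-yn-3-ol, via (R)-epoxide 13 (not isolated)
Conditions: 12 (3 equiv), DMSO, 0 °C to rt; H2O
Reagents that add atoms: none
Why: One equivalent of acetylide closes the chlorohydrin to the terminal epoxide (Williamson) and a second opens it at CH2 (SN2 alkynylation); the C–O bond at the stereocentre is never broken, so C3 stays R.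

Step 6
Reactants: 14 (R)-1-[4-(methoxymethoxy)phenyl]hex-5-yn-3-ol
Product: 16 (3R,5E)-6-bromo-1-[4-(methoxymethoxy)phenyl]hex-5-en-3-ol, via alkenylzirconocene chloride 15 (not isolated)
Conditions: Cp2Zr(H)Cl (2.3 equiv), THF, rt; NBS (1.1 equiv), 0 °C; H2O
Reagents that add atoms: N-bromosuccinimide, O=C1CCC(=O)N1Br
Why: Hydrozirconation (Schwartz) adds Zr–H syn with zirconium at the terminal carbon, and bromodezirconation with retention gives the E-alkenyl bromide; the extra equivalent of hydride covers the free OH.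

Step 7 (key step)
Reactants: 8 5-methoxy-1,3-bis(methoxymethoxy)-2-[4-(methoxymethoxy)benzyl]benzene (3 equiv, excess recovered); 16 (3R,5E)-6-bromo-1-[4-(methoxymethoxy)phenyl]hex-5-en-3-ol
Product: 17 (3R,5E,7S)-7-[4-methoxy-2,6-bis(methoxymethoxy)phenyl]-1,7-bis[4-(methoxymethoxy)phenyl]hept-5-en-3-ol
Conditions: NiCl2(dme) (10 mol %), chiral 1,1'-diaryl-4,4'-dialkyl-2,2'-bi(2-imidazoline) ligand (12 mol %), [Ir(dF(CF3)ppy)2(dtbbpy)]PF6 (2 mol %), 4,4'-dimethoxybenzophenone (0.5 equiv), K2HPO4 (2 equiv), PhH/MeCN, blue LEDs (450 nm), 20 °C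
Reagents that add atoms: none
Why: Proposed new method: the doubly benzylic C–H of 8 is the weakest and most hydridic C–H in either partner and is cleaved by a bromine atom released from the nickel bromide under photoredox conditions (or by deprotonation of the photo-oxidised ring A radical cation); the diarylmethyl radical is trapped by the (E)-alkenylnickel bromide formed by oxidative addition of 16 to zerovalent nickel, and C–C reductive elimination from trivalent nickel inside the chiral ligand pocket, which distinguishes the flat 4-substituted ring from the 2,6-disubstituted ring A, sets C7 as S (ligand antipode chosen on a test run for that sense) while the E geometry and C3 are carried over unchanged; the closest known reaction types are the enantioselective photoredox/nickel benzylic C–H alkenylation of alkylarenes with alkenyl bromides and the nickel-catalysed asymmetric reductive coupling of benzylic radicals with vinyl bromides.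

Step 8
Reactants: 17 (3R,5E,7S)-7-[4-methoxy-2,6-bis(methoxymethoxy)phenyl]-1,7-bis[4-(methoxymethoxy)phenyl]hept-5-en-3-ol
Product: 18 (3R,5E,7S)-7-[3-bromo-4-methoxy-2,6-bis(methoxymethoxy)phenyl]-1,7-bis[4-(methoxymethoxy)phenyl]hept-5-en-3-ol
Conditions: NBS (1.0 equiv), CH2Cl2/MeCN, −40 °C, dark
Reagents that add atoms: N-bromosuccinimide, O=C1CCC(=O)N1Br
Why: Electrophilic aromatic bromination goes to the trioxygenated ring A (two equivalent free positions, each between OMOM and OMe) far faster than to the isolated alkene or the para-blocked aryl ethers, and one equivalent at low temperature stops at the monobromide.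

Step 9
Reactants: 19 1-bromo-4-(methoxymethoxy)benzene; 20 N-methoxy-N-methylprop-2-enamide
Product: 21 (2E)-N-methoxy-3-[4-(methoxymethoxy)phenyl]-N-methylprop-2-enamide
Conditions: Pd(OAc)2 (2 mol %), P(o-tol)3 (4 mol %), Et3N (2 equiv), DMF, 100 °C
Reagents that add atoms: none
Why: Mizoroki–Heck arylation of the acrylamide gives the E-cinnamoyl Weinreb amide by syn insertion and syn β-hydride elimination.

Step 10
Reactants: 18 (3R,5E,7S)-7-[3-bromo-4-methoxy-2,6-bis(methoxymethoxy)phenyl]-1,7-bis[4-(methoxymethoxy)phenyl]hept-5-en-3-ol; 21 (2E)-N-methoxy-3-[4-(methoxymethoxy)phenyl]-N-methylprop-2-enamide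
Product: 23 (2E)-1-{3-[(1S,2E,5R)-5-hydroxy-1,7-bis[4-(methoxymethoxy)phenyl]hept-2-en-1-yl]-6-methoxy-2,4-bis(methoxymethoxy)phenyl}-3-[4-(methoxymethoxy)phenyl]prop-2-en-1-one, via dilithiated aryl alkoxide 22 (not isolated)
Conditions: MeLi (1.05 equiv), THF, −78 °C; t-BuLi (2.1 equiv), −78 °C, 15 min; 21 (1.5 equiv), −78 to −20 °C; H2O
Reagents that add atoms: none
Why: Bromine–lithium exchange at −78 °C is far faster than deprotonation at C7, and Weinreb ketone synthesis (1,2-addition to the chelating amide, stable tetrahedral intermediate) delivers the chalcone without over-addition or loss of the C7 configuration.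

Step 11
Reactants: 23 (2E)-1-{3-[(1S,2E,5R)-5-hydroxy-1,7-bis[4-(methoxymethoxy)phenyl]hept-2-en-1-yl]-6-methoxy-2,4-bis(methoxymethoxy)phenyl}-3-[4-(methoxymethoxy)phenyl]prop-2-en-1-one
Product: 24 (2E)-1-{2,4-dihydroxy-3-[(1S,2E,5R)-5-hydroxy-1,7-bis(4-hydroxyphenyl)hept-2-en-1-yl]-6-methoxyphenyl}-3-(4-hydroxyphenyl)prop-2-en-1-one
Conditions: HCl (3 M aq.)/MeOH 1:4, 35 °C
Reagents that add atoms: none
Why: Acid-catalysed transacetalisation removes all five aryl MOM ethers as dimethoxymethane under conditions routinely tolerated by 2'-hydroxy-6'-methoxychalcones, and neither stereocentre is acidic or ionisable under them.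

## Compound list

Compounds 4, 6, 7, 10, 13, 15 and 22 are not isolated.

1 | 1-(methoxymethoxy)-4-methylbenzene | COCOc1ccc(C)cc1 | starting material
2 | 1-(bromomethyl)-4-(methoxymethoxy)benzene | COCOc1ccc(CBr)cc1 | intermediate
3 | 1,3-bis(methoxymethoxy)benzene | COCOc1cccc(OCOC)c1 | starting material
4 | [2,6-bis(methoxymethoxy)phenyl]lithium | COCOc1cccc(OCOC)c1[Li] | intermediate
5 | 2-[4-(methoxymethoxy)benzyl]-1,3-bis(methoxymethoxy)benzene | COCOc1ccc(Cc2c(OCOC)cccc2OCOC)cc1 | intermediate
6 | 2-{3,5-bis(methoxymethoxy)-4-[4-(methoxymethoxy)benzyl]phenyl}-4,4,5,5-tetramethyl-1,3,2-dioxaborolane | COCOc1ccc(Cc2c(OCOC)cc(B3OC(C)(C)C(C)(C)O3)cc2OCOC)cc1 | intermediate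
7 | 3,5-bis(methoxymethoxy)-4-[4-(methoxymethoxy)benzyl]phenol | COCOc1ccc(Cc2c(OCOC)cc(O)cc2OCOC)cc1 | intermediate
8 | 5-methoxy-1,3-bis(methoxymethoxy)-2-[4-(methoxymethoxy)benzyl]benzene | COCOc1ccc(Cc2c(OCOC)cc(OC)cc2OCOC)cc1 | intermediate
9 | (R)-2-(chloromethyl)oxirane [(R)-epichlorohydrin] | ClC[C@H]1CO1 | starting material
10 | 4-(methoxymethoxy)benzylmagnesium bromide | COCOc1ccc(C[Mg]Br)cc1 | intermediate
11 | (R)-1-chloro-4-[4-(methoxymethoxy)phenyl]butan-2-ol | ClC[C@H](O)CCc1ccc(OCOC)cc1 | intermediate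
12 | lithium acetylide–ethylenediamine complex | [Li+].[C-]#C.NCCN | starting material
13 | (R)-2-{2-[4-(methoxymethoxy)phenyl]ethyl}oxirane | C1[C@H](O1)CCc2ccc(OCOC)cc2 | intermediate
14 | (R)-1-[4-(methoxymethoxy)phenyl]hex-5-yn-3-ol | C#CC[C@H](O)CCc1ccc(OCOC)cc1 | intermediate
15 | (E)-alkenylzirconocene chloride of 14, with the alcohol as its chlorozirconocene alkoxide | Cl[Zr](C1C=CC=C1)(C1C=CC=C1)/C=C/C[C@H](O[Zr](Cl)(C1C=CC=C1)C1C=CC=C1)CCc1ccc(OCOC)cc1 | intermediate
16 | (3R,5E)-6-bromo-1-[4-(methoxymethoxy)phenyl]hex-5-en-3-ol | Br/C=C/C[C@H](O)CCc1ccc(OCOC)cc1 | intermediate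
17 | (3R,5E,7S)-7-[4-methoxy-2,6-bis(methoxymethoxy)phenyl]-1,7-bis[4-(methoxymethoxy)phenyl]hept-5-en-3-ol | COc1cc(OCOC)c([C@@H](/C=C/C[C@H](O)CCc2ccc(OCOC)cc2)c2ccc(OCOC)cc2)c(OCOC)c1 | intermediate
18 | (3R,5E,7S)-7-[3-bromo-4-methoxy-2,6-bis(methoxymethoxy)phenyl]-1,7-bis[4-(methoxymethoxy)phenyl]hept-5-en-3-ol | COc1cc(OCOC)c([C@@H](/C=C/C[C@H](O)CCc2ccc(OCOC)cc2)c2ccc(OCOC)cc2)c(OCOC)c1Br | intermediate
19 | 1-bromo-4-(methoxymethoxy)benzene | COCOc1ccc(Br)cc1 | starting material
20 | N-methoxy-N-methylprop-2-enamide | C=CC(=O)N(C)OC | starting material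
21 | (2E)-N-methoxy-3-[4-(methoxymethoxy)phenyl]-N-methylprop-2-enamide | CON(C)C(=O)/C=C/c1ccc(OCOC)cc1 | intermediate
22 | aryllithium/lithium alkoxide from 18 (Li in place of Br, OLi in place of OH) | COc1cc(OCOC)c([C@@H](/C=C/C[C@H](O[Li])CCc2ccc(OCOC)cc2)c2ccc(OCOC)cc2)c(OCOC)c1[Li] | intermediate
23 | (2E)-1-{3-[(1S,2E,5R)-5-hydroxy-1,7-bis[4-(methoxymethoxy)phenyl]hept-2-en-1-yl]-6-methoxy-2,4-bis(methoxymethoxy)phenyl}-3-[4-(methoxymethoxy)phenyl]prop-2-en-1-one | COc1cc(OCOC)c([C@@H](/C=C/C[C@H](O)CCc2ccc(OCOC)cc2)c2ccc(OCOC)cc2)c(OCOC)c1C(=O)/C=C/c1ccc(OCOC)cc1 | intermediate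
24 | (2E)-1-{2,4-dihydroxy-3-[(1S,2E,5R)-5-hydroxy-1,7-bis(4-hydroxyphenyl)hept-2-en-1-yl]-6-methoxyphenyl}-3-(4-hydroxyphenyl)prop-2-en-1-one | COc1cc(O)c([C@@H](/C=C/C[C@H](O)CCc2ccc(O)cc2)c2ccc(O)cc2)c(O)c1C(=O)/C=C/c1ccc(O)cc1 | target

## Step count and risks

Total: 11 steps. Longest linear sequence: 8 steps (1 → 2 → 11 → 14 → 16 → 17 → 18 → 23 → 24, i.e. steps 1, 4, 5, 6, 7, 8, 10, 11).

**Step 7 (most likely to fail).** Three things can go wrong:
- hydrogen abstraction at other weak C–H bonds (allylic C4–H of 16, MOM acetal C–H);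
- slow nickel capture of the hindered diarylmethyl radical, giving dimer;
- erosion of the C7 ratio by re-abstraction of the new C7–H.

Because C3 is already fixed, the wrong C7 sense shows up as the (3R,7R) diastereomer and can be read by HPLC.

The fallback makes the radical only at C7, by electron transfer instead of hydrogen abstraction. It sets out from 8. Deprotonation at the diarylmethane carbon (LiN(i-Pr)2/KOt-Bu, THF, −78 °C) and a CO2 quench give racemic 2-[4-methoxy-2,6-bis(methoxymethoxy)phenyl]-2-[4-(methoxymethoxy)phenyl]acetic acid F1. N-hydroxyphthalimide and N,N'-diisopropylcarbodiimide convert it into its 1,3-dioxoisoindolin-2-yl ester F2. Nickel-catalysed enantioselective decarboxylative alkenylation of this redox-active ester with 16 (NiBr2(diglyme), chiral indanyl bis(oxazoline), tetrakis(dimethylamino)ethylene as reductant, NaI, DMA, −5 °C) comes back to the route at 17.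

**Step 10.** The di-ortho-substituted aryllithium may add sluggishly to the cinnamoyl amide or add in a conjugate sense. The fallback builds the enone by aldol condensation instead. It sets out from 18. The same exchange (MeLi, then t-BuLi, −78 °C) is quenched with the small electrophile N-methoxy-N-methylacetamide to give 1-{3-[(1S,2E,5R)-5-hydroxy-1,7-bis[4-(methoxymethoxy)phenyl]hept-2-en-1-yl]-6-methoxy-2,4-bis(methoxymethoxy)phenyl}ethanone F3. Separately 19 is converted with Mg and then DMF into 4-(methoxymethoxy)benzaldehyde F4. Claisen–Schmidt condensation of the two (Ba(OH)2 or KOH, EtOH, rt; C7–H is far too weakly acidic to epimerise) comes back to the route at 23.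

**Step 4.** 4-Alkoxybenzyl bromides form Grignard reagents with much Wurtz dimer. The fallback avoids any benzylic organometallic and sets out from 19. Heck arylation of allyl alcohol with chain-walking (Pd(OAc)2, Bu4NCl, NaHCO3, DMF, 50 °C) gives 3-[4-(methoxymethoxy)phenyl]propanal F5. Catalytic asymmetric propargylation with allenylboronic acid pinacol ester and a chiral BINOL-derived phosphoric acid (antipode chosen to give R) comes back to the route at 14.

## Further compounds

F1 | step 7 | rac-2-[4-methoxy-2,6-bis(methoxymethoxy)phenyl]-2-[4-(methoxymethoxy)phenyl]acetic acid | COCOc1ccc(C(C(=O)O)c2c(OCOC)cc(OC)cc2OCOC)cc1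
F2 | step 7 | 1,3-dioxoisoindolin-2-yl rac-2-[4-methoxy-2,6-bis(methoxymethoxy)phenyl]-2-[4-(methoxymethoxy)phenyl]acetate | COCOc1ccc(C(C(=O)ON2C(=O)c3ccccc3C2=O)c2c(OCOC)cc(OC)cc2OCOC)cc1
F3 | step 10 | 1-{3-[(1S,2E,5R)-5-hydroxy-1,7-bis[4-(methoxymethoxy)phenyl]hept-2-en-1-yl]-6-methoxy-2,4-bis(methoxymethoxy)phenyl}ethanone | COc1cc(OCOC)c([C@@H](/C=C/C[C@H](O)CCc2ccc(OCOC)cc2)c2ccc(OCOC)cc2)c(OCOC)c1C(C)=O
F4 | step 10 | 4-(methoxymethoxy)benzaldehyde | COCOc1ccc(C=O)cc1
F5 | step 4 | 3-[4-(methoxymethoxy)phenyl]propanal | COCOc1ccc(CCC=O)cc1
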